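**Plan**
1. Retrosynthesis: the C1 ketone and the C2′ hydroxyl are re-joined as a five-membered silyl ketal (C1–O–C2′–C1′–C6) and the C6 hydroxyl is silylated; the C4 carbinol goes back to a ketone; then C4–C5 and C1–C6 are cut together (retro-[4+2] after re-closing a C1–O–C4 bridge).
2. This leaves a 2-alkoxy-5-silyloxyfuran (C1 to C4, the alkoxy oxygen being the C2′ oxygen) tied through O–C2′–C1′ to the silyl enol ether C5H2=C6(OSi) of a methyl ketone.
3. Enabling feature: C1(=O)–C2=C3–C4(OH) is a cis-butene with oxygen on both ends, i.e. the four carbons of a 2,5-dioxyfuran; C1=O and the C2′ oxygen are 1,4-related through C6–C1′, so the side-chain oxygen can serve as the furan alkoxy group, the tether and later the ketal; C5–C6(OH) is the enol of an aldol-type methyl ketone.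
4. Forward: chain with C2′ (allylboration), butenolide acetal, Wacker ketone, double silylation, then one intramolecular Diels–Alder/bridge opening closes the cyclohexene and the oxolane rings; C4 reduction; unmasking.
5. Stereochemistry: C2′ by reagent-controlled allylboration; C6 from C2′ through the tether in the cycloaddition; C4 by hydride addition anti to the axial C6 silyloxy group; the Z-olefin comes with the aldehyde; the acetal epimers converge when the furan forms.

Key step: step 5

Remark: (9Z)-hexadec-9-enal and 5-hydroxyfuran-2(5H)-one are taken as purchasable; ring atoms are called C1 (C=O) to C6 (quaternary carbinol) and side-chain atoms C1′, C2′ as in the target.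

**Step 1**
Reactants: 1 (9Z)-hexadec-9-enal
Product: 3 (4S,12Z)-nonadeca-1,12-dien-4-ol, via borinate ester 2 (not isolated)
Conditions: (+)-Ipc2B(allyl), Et2O, −78 °C; then NaOH, H2O2, 0 °C to rt
Reagents that add atoms: (+)-B-allyldiisopinocampheylborane, C=CCB([C@H]1C[C@H]2C[C@@H]([C@@H]1C)C2(C)C)[C@H]1C[C@H]2C[C@@H]([C@@H]1C)C2(C)C
Why: Brown allylboration through a chair six-membered transition state; the (+)-Ipc2B reagent (from (−)-α-pinene) adds allyl to the Re face of an unbranched aldehyde and should give the (S)-carbinol, while the isolated Z-olefin is inert.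

**Step 2**
Reactants: 3 (4S,12Z)-nonadeca-1,12-dien-4-ol; 4 5-hydroxyfuran-2(5H)-one
Product: 5 5-{[(4S,12Z)-nonadeca-1,12-dien-4-yl]oxy}furan-2(5H)-one (both acetal epimers)
Conditions: 4 (2.5 equiv), CSA (5 mol%), toluene, 4 Å MS, 80 °C
Reagents that add atoms: none
Why: Acid-catalysed acetalisation of the lactol with a secondary alcohol (pseudo-ester formation); both epimers at the acetal carbon are carried on because this carbon becomes sp2 in step 4.

**Step 3**
Reactants: 5 5-{[(4S,12Z)-nonadeca-1,12-dien-4-yl]oxy}furan-2(5H)-one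
Product: 6 5-{[(4S,12Z)-2-oxononadec-12-en-4-yl]oxy}furan-2(5H)-one
Conditions: PdCl2 (10 mol%), CuCl, O2 (1 atm), DMF/H2O 7:1, rt
Reagents that add atoms: water, O
Why: Tsuji–Wacker oxidation; Markovnikov hydroxypalladation of the terminal alkene should give the methyl ketone, the Z-1,2-disubstituted olefin and the electron-poor butenolide reacting much more slowly.

**Step 4**
Reactants: 6 5-{[(4S,12Z)-2-oxononadec-12-en-4-yl]oxy}furan-2(5H)-one
Product: 8 triethyl{[5-({(4S,12Z)-2-[(triethylsilyl)oxy]nonadeca-1,12-dien-4-yl}oxy)furan-2-yl]oxy}silane, via monosilylated furyl ketone 7 (not isolated)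
Conditions: LiHMDS (2.4 equiv), TESCl (3 equiv), Et3N, THF, −78 °C (in-situ quench); pentane, cold NaHCO3; used without chromatography
Reagents that add atoms: chlorotriethylsilane, CC[Si](Cl)(CC)CC
Why: Kinetic double deprotonation with in-situ O-silylation (silyl enol ether formation): the butenolide γ-H goes first to the aromatic furan-2-olate, which merges both acetal epimers, and the methyl ketone is then deprotonated on the CH3 side, giving the 2-alkoxy-5-silyloxyfuran and the terminal silyl enol ether.

**Step 5**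
Reactants: 8 triethyl{[5-({(4S,12Z)-2-[(triethylsilyl)oxy]nonadeca-1,12-dien-4-yl}oxy)furan-2-yl]oxy}silane
Product: 10 (2S,3aR,7aR)-2-[(8Z)-pentadec-8-en-1-yl]-3a,7a-bis[(triethylsilyl)oxy]-3,3a,4,7a-tetrahydro-1-benzofuran-5(2H)-one, via oxa-bridged cycloadduct 9 (not isolated)
Conditions: toluene (0.01 M, degassed), BHT (cat.), 110 °C, sealed tube
Reagents that add atoms: none
Why: Proposed new method: an intramolecular Diels–Alder reaction of the furan (π4s; the carbon bearing the tether oxygen becomes C1, the carbon bearing OSiEt3 becomes C4) with the tethered 1,1-disubstituted silyl enol ether (π2s) forms C1–C6 and C4–C5 at once and gives the oxygen-bridged bis-ketal 9, whose bridge then opens at C4 with a 1,3 O-to-O silyl shift to the enone 10, an irreversible, strain-releasing step that should pull the reversible cycloaddition forward although both partners are electron-rich. The closest known reaction type is the thermal intramolecular Diels–Alder reaction of 2-amidofurans tethered through nitrogen to unactivated alkenes with subsequent opening of the oxygen bridge, together with the intermolecular Diels–Alder chemistry of 2,5-bis(silyloxy)furans. The cyclohexene ring closes by the [4+2] cycloaddition in the type-1 intramolecular mode with the three-atom tether O–C2′–C1′ on the diene terminus, and the oxolane ring closes in the same event through the C1–C6 bond, exo-fused (tether arm syn to the oxygen bridge), which leaves a trans-fused bicycle after the bridge opens. C6 is the new permanent stereocentre and is controlled by C2′: in the forming oxolane C6 is the envelope flap and carries the endo OSiEt3 group pseudo-axially, so the pentadecenyl chain on C2′ should take the opposite face, which corresponds to 6R from 2′S; the ketal carbon C1 is a temporary stereocentre fixed by the tether. The step needs regiochemistry (C1 to C6, C4 to C5), secured by the tether, and π-facial selectivity at the enol ether, secured by the 1,3-relationship between the C2′ substituent and the endo silyloxy group; C4 stays at the ketone level and the ketal at C1 keeps the two carbonyls of the ene-dione apart.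

**Step 6**
Reactants: 10 (2S,3aR,7aR)-2-[(8Z)-pentadec-8-en-1-yl]-3a,7a-bis[(triethylsilyl)oxy]-3,3a,4,7a-tetrahydro-1-benzofuran-5(2H)-one
Product: 12 (2S,3aS,5S,7aR)-2-[(8Z)-pentadec-8-en-1-yl]-3a,7a-bis[(triethylsilyl)oxy]-2,3,3a,4,5,7a-hexahydro-1-benzofuran-5-ol, via diisobutylaluminium alkoxide 11 (not isolated)
Conditions: DIBAL-H (1.3 equiv), toluene/CH2Cl2, −78 °C; Rochelle salt
Reagents that add atoms: none
Why: Substrate-controlled 1,2-reduction of the only free carbonyl (C1 is a ketal): in the trans-fused, locked bicycle the C6 silyloxy group is axial and syn-axial to one face of C4, so the bulky aluminium hydride should add from the other face and place the new hydroxyl cis to the C6 oxygen (4S in target numbering).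

**Step 7**
Reactants: 12 (2S,3aS,5S,7aR)-2-[(8Z)-pentadec-8-en-1-yl]-3a,7a-bis[(triethylsilyl)oxy]-2,3,3a,4,5,7a-hexahydro-1-benzofuran-5-ol
Product: 14 (4S,6R)-4,6-dihydroxy-6-[(2S,10Z)-2-hydroxyheptadec-10-en-1-yl]cyclohex-2-en-1-one, via 6-O-triethylsilyl enone 13 (not isolated)
Conditions: HF·pyridine, pyridine, THF, 0 °C to rt
Reagents that add atoms: none
Why: Global desilylation: loss of the anomeric silyl group lets the hemiketal collapse to the C1 enone and the free C2′ hydroxyl, and the tertiary silyl ether is then cleaved under the same buffered HF conditions, which the 4-hydroxy-enone should tolerate.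

**Compound list**
1 | (9Z)-hexadec-9-enal | CCCCCC/C=C\CCCCCCCC=O | starting material
2 | (4S,12Z)-nonadeca-1,12-dien-4-yl bis[(1S,2R,3S,5S)-isopinocampheyl]borinate | CCCCCC/C=C\CCCCCCC[C@@H](CC=C)OB([C@H]1C[C@H]2C[C@@H]([C@@H]1C)C2(C)C)[C@H]1C[C@H]2C[C@@H]([C@@H]1C)C2(C)C | intermediate
3 | (4S,12Z)-nonadeca-1,12-dien-4-ol | CCCCCC/C=C\CCCCCCC[C@H](O)CC=C | intermediate
4 | 5-hydroxyfuran-2(5H)-one | OC1OC(=O)C=C1 | starting material
5 | 5-{[(4S,12Z)-nonadeca-1,12-dien-4-yl]oxy}furan-2(5H)-one (both acetal epimers) | CCCCCC/C=C\CCCCCCC[C@@H](CC=C)OC1OC(=O)C=C1 | intermediate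
6 | 5-{[(4S,12Z)-2-oxononadec-12-en-4-yl]oxy}furan-2(5H)-one (both acetal epimers) | CCCCCC/C=C\CCCCCCC[C@@H](CC(C)=O)OC1OC(=O)C=C1 | intermediate
7 | (4S,12Z)-4-({5-[(triethylsilyl)oxy]furan-2-yl}oxy)nonadec-12-en-2-one | CCCCCC/C=C\CCCCCCC[C@@H](CC(C)=O)Oc1ccc(O[Si](CC)(CC)CC)o1 | intermediate
8 | triethyl{[5-({(4S,12Z)-2-[(triethylsilyl)oxy]nonadeca-1,12-dien-4-yl}oxy)furan-2-yl]oxy}silane | CCCCCC/C=C\CCCCCCC[C@@H](CC(=C)O[Si](CC)(CC)CC)Oc1ccc(O[Si](CC)(CC)CC)o1 | intermediate
9 | oxygen-bridged bis-ketal cycloadduct: 2-[(8Z)-pentadec-8-enyl]-3a,5-bis(triethylsilyloxy)-2,3,3a,4-tetrahydro-5H-5,7a-epoxy-1-benzofuran, oxolane exo-fused, chain anti to the 3a-silyloxy group | CCCCCC/C=C\CCCCCCC[C@H]1C[C@@]2(O[Si](CC)(CC)CC)C[C@]3(O[Si](CC)(CC)CC)C=C[C@@]2(O1)O3 | intermediate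
10 | (2S,3aR,7aR)-2-[(8Z)-pentadec-8-en-1-yl]-3a,7a-bis[(triethylsilyl)oxy]-3,3a,4,7a-tetrahydro-1-benzofuran-5(2H)-one | CCCCCC/C=C\CCCCCCC[C@H]2C[C@@]1(O[Si](CC)(CC)CC)CC(=O)C=C[C@]1(O[Si](CC)(CC)CC)O2 | intermediate
11 | diisobutylaluminium alkoxide of 12 | CCCCCC/C=C\CCCCCCC[C@H]2C[C@@]1(O[Si](CC)(CC)CC)C[C@H](O[Al](CC(C)C)CC(C)C)C=C[C@]1(O[Si](CC)(CC)CC)O2 | intermediate
12 | (2S,3aS,5S,7aR)-2-[(8Z)-pentadec-8-en-1-yl]-3a,7a-bis[(triethylsilyl)oxy]-2,3,3a,4,5,7a-hexahydro-1-benzofuran-5-ol | CCCCCC/C=C\CCCCCCC[C@H]2C[C@@]1(O[Si](CC)(CC)CC)C[C@H](O)C=C[C@]1(O[Si](CC)(CC)CC)O2 | intermediate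
13 | (4S,6R)-4-hydroxy-6-[(2S,10Z)-2-hydroxyheptadec-10-en-1-yl]-6-[(triethylsilyl)oxy]cyclohex-2-en-1-one | CCCCCC/C=C\CCCCCCC[C@H](O)C[C@@]1(O[Si](CC)(CC)CC)C[C@H](O)C=CC1=O | intermediate
14 | (4S,6R)-4,6-dihydroxy-6-[(2S,10Z)-2-hydroxyheptadec-10-en-1-yl]cyclohex-2-en-1-one | CCCCCC/C=C\CCCCCCC[C@H](O)C[C@@]1(O)C[C@H](O)C=CC1=O | target

**Totals**
Total step count: 7. Longest linear sequence: 7 steps (1 to 14).

**Steps most likely to fail**

Step 5 (proposed new method). The cycloaddition may not take place, or may revert, because diene and dienophile are both electron-rich; the bis-oxygenated furan may also be lost by desilylation or oligomerisation at the temperature needed. The fallback uses known reactions only and makes the ring by two polar C–C bond formations instead of a cycloaddition; it sets out from 3 and comes back at 14. Silylation of 3 (TBSOTf, 2,6-lutidine) should give the tert-butyldimethylsilyl ether F1, and Tsuji–Wacker oxidation the methyl ketone F2. Its kinetic boron enolate (Ipc2BCl, Et3N; the antipode that gives the 4R carbinol by reagent control, to be checked by Mosher analysis) would add to 4,4-dimethoxybutanal to give the aldol F3, whose new carbinol carbon becomes C4. Silylation would give the bis-silyl ether F4, and acetal hydrolysis (PPTS, wet acetone) the keto-aldehyde F5. An aminoindanol-derived chiral triazolylidene carbene (Et3N, toluene) should then close the six-membered ring by an intramolecular crossed aldehyde–ketone benzoin reaction to the acyloin F6, with catalyst control at C6. IBX dehydrogenation, which can only go towards C2–C3 because C6 is quaternary, would give the enone F7, and HF·pyridine would give 14.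

Step 6. Hydride delivery may occur from the face syn to the axial silyloxy group (the torsionally preferred axial attack), or the ring fusion may have epimerised at the ketal carbon so that the facial bias is lost; either gives the wrong carbinol configuration. The fallback corrects the centre by inversion instead of re-tuning the reduction; it sets out from 10 and comes back at 12. The reduction then gives mainly the 5-epimeric alcohol F8, the only free hydroxyl in the molecule; Mitsunobu reaction (4-nitrobenzoic acid, PPh3, DIAD) should give the inverted 4-nitrobenzoate F9, and brief methanolysis (K2CO3, MeOH, 0 °C) would give 12.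

Step 3. The oxidation has to tell three olefins apart in an acidic aqueous Pd/Cu medium; the acetal may hydrolyse, the acetal oxygen may steer part of the material to the aldehyde, and Pd–H may start to isomerise the Z-olefin on long reaction times. The fallback oxidises before the acetal exists and makes the acetal under neutral conditions; it sets out from 3 (with 4) and comes back at 6. Tsuji–Wacker oxidation of the free homoallylic alcohol 3 should give the β-hydroxy ketone F10; lactol 4 is converted (Boc2O, DMAP) into its tert-butyl carbonate F11; Tsuji–Trost allylic etherification (Pd2(dba)3·CHCl3, PPh3, CH2Cl2, 0 °C) of F10 with F11 would give 6 without acid or heat.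

**Further compounds**
F1 | step 5 | tert-butyl(dimethyl){[(4S,12Z)-nonadeca-1,12-dien-4-yl]oxy}silane | CCCCCC/C=C\CCCCCCC[C@@H](CC=C)O[Si](C)(C)C(C)(C)C
F2 | step 5 | (4S,12Z)-4-[(tert-butyldimethylsilyl)oxy]nonadec-12-en-2-one | CCCCCC/C=C\CCCCCCC[C@@H](CC(C)=O)O[Si](C)(C)C(C)(C)C
F3 | step 5 | (4R,8S,16Z)-8-[(tert-butyldimethylsilyl)oxy]-4-hydroxy-1,1-dimethoxytricos-16-en-6-one | CCCCCC/C=C\CCCCCCC[C@@H](CC(=O)C[C@H](O)CCC(OC)OC)O[Si](C)(C)C(C)(C)C
F4 | step 5 | (4R,8S,16Z)-4,8-bis[(tert-butyldimethylsilyl)oxy]-1,1-dimethoxytricos-16-en-6-one | CCCCCC/C=C\CCCCCCC[C@@H](CC(=O)C[C@H](O[Si](C)(C)C(C)(C)C)CCC(OC)OC)O[Si](C)(C)C(C)(C)C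
F5 | step 5 | (4R,8S,16Z)-4,8-bis[(tert-butyldimethylsilyl)oxy]-6-oxotricos-16-enal | CCCCCC/C=C\CCCCCCC[C@@H](CC(=O)C[C@H](O[Si](C)(C)C(C)(C)C)CCC=O)O[Si](C)(C)C(C)(C)C
F6 | step 5 | 4-O,2′-O-bis(tert-butyldimethylsilyl) ether of 2,3-dihydro-14 (saturated acyloin, configuration as in 14) | CCCCCC/C=C\CCCCCCC[C@H](O[Si](C)(C)C(C)(C)C)C[C@@]1(O)C[C@H](O[Si](C)(C)C(C)(C)C)CCC1=O
F7 | step 5 | 4-O,2′-O-bis(tert-butyldimethylsilyl) ether of 14 | CCCCCC/C=C\CCCCCCC[C@H](O[Si](C)(C)C(C)(C)C)C[C@@]1(O)C[C@H](O[Si](C)(C)C(C)(C)C)C=CC1=O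
F8 | step 6 | 5-epimer of 12, (2S,3aS,5R,7aR) | CCCCCC/C=C\CCCCCCC[C@H]2C[C@@]1(O[Si](CC)(CC)CC)C[C@@H](O)C=C[C@]1(O[Si](CC)(CC)CC)O2
F9 | step 6 | 4-nitrobenzoate of 12 | CCCCCC/C=C\CCCCCCC[C@H]2C[C@@]1(O[Si](CC)(CC)CC)C[C@H](OC(=O)c3ccc(cc3)[N+](=O)[O-])C=C[C@]1(O[Si](CC)(CC)CC)O2
F10 | step 3 | (4S,12Z)-4-hydroxynonadec-12-en-2-one | CCCCCC/C=C\CCCCCCC[C@H](O)CC(C)=O
F11 | step 3 | tert-butyl 5-oxo-2,5-dihydrofuran-2-yl carbonate | CC(C)(C)OC(=O)OC1OC(=O)C=C1
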